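## Analysis of the target

The target is a 13(16)-cycloabietane in which C1 is also bonded to C11. A cyclobutane (C1–C10–C9–C11) therefore carries ring A on its C1–C10 edge, ring B on its C9–C10 edge and ring C on its C9–C11 edge. C13 is the spiro atom of a methylcyclopropane (C13, C15, C16, with methyl C17 on C15). Atoms are numbered as in the abietanes, and β means the face of the C10 methyl group.

There are eleven stereocentres. H-1, CH3-10, OH-9 and OH-11 all lie on the β face of the four-membered ring. H-5 is α (trans A/B) and H-8 is β (cis B/C). The 6-acetoxy group is β and axial, OH-7 is α and axial, and the 12-acetoxy group is α and trans to OH-11. C15 sits on the α face of ring C with its methyl on the side of the C14 carbonyl.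

The sensitive parts are the vicinal tertiary cyclobutanediol (ring change in acid), the β-hydroxy ketone arrays O9–C9–C8–C14=O and O7–C7–C8–C14=O (retro-aldol and elimination in base), the epimerisable C8, two acetates next to free hydroxyls, and the acyl cyclopropane. The difficulty is the cluster of four contiguous fully substituted carbons (C9, C10, C11, C13) around a strained ring, together with seven oxygen functions at four different oxidation and protection states.

The plan rests on one feature: bond C9–C10 belongs to both ring B and the cyclobutane, and C11 next to it is oxygenated. A cyclobutenone with C9=C10 as its double bond and C11 as its carbonyl can therefore act as dienophile toward a diene C5=C6–C7=C8 hung from C1 through C2–C4, closing rings A and B together.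

## Retrosynthetic reasoning

**49 to 46 (O–Si, O–acyl and C12–H).** 49 is traced to its 7,9-bis-silyl ether 48, to the C12 alcohol 47 and to the α-ketol 46. With O-7 and O-9 silylated, each acylation meets only the hydroxyl that is to be acylated plus an inert tertiary one. The C12 centre is made from the ketone under direction by the 11-hydroxyl, which gives the required trans relation.

**46 to 45 (C11–C12).** Ring C is opened between C11 and C12, which leads to the keto aldehyde 45. This bond joins a tertiary carbinol to a carbon flanked by two quaternary centres, so a polar union of an acyl-anion carbon (C12) with the strained C11 ketone is the natural choice. C11 is the very carbonyl that the cycloaddition leaves behind. Because C12 is tied to C8, the new hydroxyl can only end cis to O-9.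

**45 to 34 plus 40 (C13–C14).** Cutting C13–C14 separates the core aldehyde 34 from the cyclopropyl bromide 40. The cyclopropane then arrives as a finished, enantiopure unit. A cyclopropyl anion keeps its configuration, so the bond forms with retention and C14 ends cis to the C15 methyl, which an enolate alkylation would not give. 40 goes back to crotonaldehyde 35 through the bromo allylic alcohol 38, whose (Z) geometry becomes the cis relation of bromine and methyl.

**34 to 27 (ring B oxygen pattern and C8).** The 6β-acetoxy and 7α-silyloxy groups of 34 come from the enol ether C6=C7 of 27 by epoxidation and reduction, both from the open α face. The formyl group comes from the CH2O substituent on C8, and its equatorial position from base equilibration. The C11 ketone of 27 is carried as a silylated carbinol (30 to 43) while hydrides and the organometallic are used, and is restored in 45.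

**27 to 26 (C5–C10 and C8–C9, the key disconnection).** Both bonds of ring B that end on the cyclobutane are cut. This opens rings A and B at once and removes four stereocentres. The result is 26, a 2-silyloxy-3-methylcyclobutenone tied through C1–C4 to a 2-silyloxy diene. No other pair of bonds removes as much complexity, and the C9 oxygen and C10 methyl are already on the dienophile.

**26 to 18 (the cyclobutenone).** The diene of 26 is the silyl enol ether of enone 25, made from 23. A 3-methyl-4-alkylcyclobutane-1,2-dione cannot be enolised toward the methyl-bearing carbon with any certainty, and enolisation toward C1 would also destroy the only controlling stereocentre. The methyl is therefore put in last: 23 comes from 21 by conjugate addition and dehydrogenation. In the dione 20, C10 is a CH2 and the only accessible enolisation site, so 21 forms regioselectively. 20 comes from succinate 18 by reductive C9–C11 bond formation through 19, which does not touch C1.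

**18 to 4 and 13 (C1, C2–C6, C6–C7).** C1 is set by alkylating lactone 4 anti to its bulky substituent, giving 6. The C3 stereocentre thus relays chirality to C1 and is later erased as the C3 ketone. The side chain is grown from the vinyl group of 6 (to aldehyde 9), and the C6–C7 bond is made with vinyl iodide 13 by a coupling that tolerates lactone and ester. A neopentyl C5 nucleophile or a β-oxygenated C2 organometallic would not be workable.

**4 to 1 (C3–C4).** Reverse prenylation of aldehyde 1 creates C3 and the quaternary C4 in one step, and the product closes to the lactone on its own ester.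

## Alternatives that were turned down

**Alternative 1:** Ring C is opened last, at C8–C14 together with O–C7. The forward step is an intramolecular nitrile oxide cycloaddition: NaOCl oxidation of aldoxime A2 (C7=C8 alkene in ring B, the oxime carbon C14 on C13, 9,11-diol as acetonide) gives isoxazoline A1, and N–O cleavage would later reveal the 7-hydroxyl and the 14-ketone.
- For it: one step makes C8–C14, puts O-7 cis to the new bond, enforces the cis B/C fusion, and keeps the fragile β-hydroxy ketone masked. On the C7/C8/C14 triad it is stronger than the chosen route, which needs an enol ether oxidation, an epimerisation and a separate C–C bond formation.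
- Against it: A2 must already contain the cyclobutanediol, rings A and B, the C11–C12 bond and the spirocyclopropane, so the hardest part of the molecule is left unsolved. It also needs a C7=C8 alkene next to the quaternary C9, and reductive N–O cleavage beside an acyl cyclopropane.
- Comparison: it is an endgame tactic and adds steps before it. The chosen strategy offers in its place the core with four stereocentres early, from a precursor with two.

**Alternative 2:** The cyclopropane is disconnected at C13–C15 inside a ring C spirodienone. The forward step is a dearomatising para-alkylation: the phenoxide of A4 displaces its own secondary mesylate with inversion and gives A3.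
- For it: C15 comes from a cheap chiral carbinol, the step is stereospecific and very short, and the aromatic start is trivial. For the spiro unit it is stronger than the chosen route, which spends four steps on fragment 40 and an organocerium addition.
- Against it: A3 contains ring C only, and C8, C9, C11, C12 and C14 are all still sp2. C9 and C11 must become the carbinols of a cyclobutane, with no bond-forming step in view. The two similar oxygenated carbons must be told apart to decide which side the methyl faces, and the spirodienone is prone to dienone–phenol rearrangement and homoconjugate opening.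
- Comparison: it is economical for one ring but moves all the risk into later annulations without precedent. The chosen strategy closes two rings on the cyclobutane in one step.

**Alternative 3:** The cyclobutane is made by contracting a cyclopentanone. Irradiation of diazo ketone A6 in methanol would move C9 from C12 to C11 and give ester A5.
- For it: photochemical Wolff contraction is a dependable entry to cyclobutanes. The C9 oxygen, the C10 methyl and the trans A/B fusion are fixed beforehand, so there is no endo/exo question. In stereochemical certainty it is stronger than the chosen key step, and the ester carbon is C12.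
- Against it: a 6-6-5 tricycle with the oxygenated quaternary C9 must be built first and then shrunk. Diazo transfer must occur at a hindered position, the migrating carbon is fully substituted, C11 emerges as a C–H that needs later hydroxylation on a crowded cyclobutane, and ring C still requires several C–C bonds from a vinyl group.
- Comparison: it is longer and more linear. The chosen strategy reaches the same tricyclic stage in one ring-forming step, at the price of a less certain transition-state preference.

Key step: step 18

## Route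

Assumption: the carbinol centres made at C6 (step 7), C11 (step 20) and C14 (step 30) are carried as epimer mixtures because each is oxidised to a ketone later; atoms are numbered as in the abietanes and β is the face of the C10 methyl group.

Step 1
Reactants: 1 methyl 4-oxobutanoate
Product: 4 (5S)-5-(2-methylbut-3-en-2-yl)oxolan-2-one, via borinate 2 (not isolated), via hydroxy ester 3 (not isolated)
Conditions: (+)-Ipc2BOMe, prenylMgCl, Et2O, −78 °C; 1, −78 °C; NaBO3·4H2O, H2O; TsOH (cat.), PhMe, rt
Reagents that add atoms: prenylmagnesium chloride, CC(C)=CC[Mg]Cl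
Why: Reverse prenylboration: the γ-carbon of the prenylborane adds to the aldehyde through a closed chair transition state, so the quaternary C4 and the C3 carbinol form together. The isopinocampheyl groups (from (−)-α-pinene) should select the face that gives the (S)-alcohol, which lactonises onto its ester.

Step 2
Reactants: 4 (5S)-5-(2-methylbut-3-en-2-yl)oxolan-2-one
Product: 6 methyl 2-[(3S,5S)-5-(2-methylbut-3-en-2-yl)-2-oxooxolan-3-yl]acetate, via lithium enolate 5 (not isolated)
Conditions: LiN(SiMe3)2, THF, −78 °C; BrCH2CO2Me, −78 → −40 °C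
Reagents that add atoms: methyl bromoacetate, COC(=O)CBr
Why: Alkylation of a γ-substituted butyrolactone enolate. The electrophile enters anti to the tert-alkyl group on C3, which sets C1 trans to it.

Step 3
Reactants: 6 methyl 2-[(3S,5S)-5-(2-methylbut-3-en-2-yl)-2-oxooxolan-3-yl]acetate
Product: 8 primary alcohol (C6–OH), via alkylborane 7 (not isolated)
Conditions: 9-BBN-H, THF, 40 °C; H2O2, aq. NaOAc, 0 °C → rt
Reagents that add atoms: hydrogen peroxide, OO
Why: Hydroboration–oxidation. The bulky borane adds boron to the terminal carbon of the hindered vinyl group and does not reduce lactone or ester; buffered peroxide avoids saponification.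

Step 4
Reactants: 8 primary alcohol (C6–OH)
Product: 9 aldehyde (C6)
Conditions: Dess–Martin periodinane, NaHCO3, CH2Cl2, 0 °C → rt
Reagents that add atoms: none
Why: Dess–Martin oxidation of a primary alcohol under buffered, non-basic conditions, which leaves the C1 centre α to the lactone carbonyl intact.

Step 5
Reactants: 10 prop-2-yn-1-ol
Product: 11 1-methoxy-4-[(prop-2-yn-1-yloxy)methyl]benzene
Conditions: NaH, 4-MeOC6H4CH2Cl, Bu4NI (cat.), THF, 0 °C → rt
Reagents that add atoms: 4-methoxybenzyl chloride, COc1ccc(CCl)cc1
Why: Williamson ether synthesis on an unhindered primary alkoxide.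

Step 6
Reactants: 11 1-methoxy-4-[(prop-2-yn-1-yloxy)methyl]benzene
Product: 13 (E)-vinyl iodide, via alkenylzirconocene 12 (not isolated)
Conditions: Cp2Zr(H)Cl, THF, rt; I2, 0 °C
Reagents that add atoms: iodine, II
Why: Hydrozirconation–iodination. Syn addition of Zr–H puts the metal on the terminal carbon and iodinolysis proceeds with retention, giving the (E)-iodide.

Step 7
Reactants: 9 aldehyde (C6); 13 (E)-vinyl iodide
Product: 14 allylic alcohol (C6 epimers)
Conditions: CrCl2, NiCl2 (cat.), DMSO, rt
Reagents that add atoms: none
Why: Nozaki–Hiyama–Kishi coupling. The alkenylchromium species adds only to the aldehyde, tolerates lactone and ester, and keeps the (E) geometry; the C6 configuration is irrelevant.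

Step 8
Reactants: 14 allylic alcohol (C6 epimers)
Product: 15 triethylsilyl ether of 14
Conditions: Et3SiCl, imidazole, DMF, 0 °C → rt
Reagents that add atoms: chlorotriethylsilane, CC[Si](Cl)(CC)CC
Why: Standard silylation. The triethylsilyl group masks O-6 through the basic and reducing steps and can later be removed in the presence of tert-butyldimethylsilyl groups.

Step 9
Reactants: 15 triethylsilyl ether of 14
Product: 17 bis(4-methoxybenzyl) succinate with O-3 as 4-methoxybenzyl ether, via dilithium salt 16 (not isolated)
Conditions: LiOH, THF/H2O, 0 °C → rt; evaporate; NaH, 4-MeOC6H4CH2Cl, Bu4NI, DMF, 0 °C → rt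
Reagents that add atoms: lithium hydroxide, [Li+].[OH-]; 4-methoxybenzyl chloride, COc1ccc(CCl)cc1
Why: Saponification opens lactone and ester, and the carboxylate salt cannot relactonise. Exhaustive O-alkylation then fixes O-3 as an ether that is later removed together with the one on O-14.

Step 10
Reactants: 17 bis(4-methoxybenzyl) succinate
Product: 18 dimethyl succinate (2S, side chain 2S)
Conditions: K2CO3, MeOH, rt
Reagents that add atoms: methanol, CO
Why: Base-catalysed transesterification of the activated benzylic esters gives the methyl esters needed for the acyloin step. The ether groups are inert, and mild carbonate at room temperature should not epimerise C1.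

Step 11
Reactants: 18 dimethyl succinate
Product: 19 (3S)-3-alkyl-1,2-bis(trimethylsilyloxy)cyclobut-1-ene
Conditions: Na (dispersion), Me3SiCl, PhMe, 45 °C, ultrasound
Reagents that add atoms: chlorotrimethylsilane, C[Si](C)(C)Cl
Why: Rühlmann acyloin condensation. Silyl trapping of the enediolate and of methoxide makes the four-membered ring closure of succinates efficient, and the C1 centre is not involved.

Step 12
Reactants: 19 (3S)-3-alkyl-1,2-bis(trimethylsilyloxy)cyclobut-1-ene
Product: 20 (3S)-3-alkylcyclobutane-1,2-dione
Conditions: Br2 (1.0 equiv), CH2Cl2, −78 °C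
Reagents that add atoms: none
Why: Oxidation of an enediol bis-silyl ether by bromine with loss of two silyl bromides. The electron-rich tetrasubstituted double bond should react far faster than the disubstituted alkene or the anisyl rings at −78 °C.

Step 13
Reactants: 20 (3S)-3-alkylcyclobutane-1,2-dione
Product: 21 (4S)-4-alkyl-2-(tert-butyldimethylsilyloxy)cyclobut-2-en-1-one
Conditions: tBuMe2SiOTf (1.05 equiv), Et3N, CH2Cl2, −78 °C
Reagents that add atoms: tert-butyldimethylsilyl trifluoromethanesulfonate, CC(C)(C)[Si](C)(C)OS(=O)(=O)C(F)(F)F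
Why: Soft enolisation, as in the enol silylation of cyclic 1,2-diones to 2-silyloxy enones. The unhindered C10 methylene is deprotonated in preference to the C1 methine shielded by the side chain, so the enol ether forms toward C10 and C1 keeps its configuration.

Step 14
Reactants: 21 (4S)-4-alkyl-2-(tert-butyldimethylsilyloxy)cyclobut-2-en-1-one
Product: 23 (4S)-4-alkyl-2-(tert-butyldimethylsilyloxy)-3-methylcyclobut-2-en-1-one, via methylated lithium enolate 22 (not isolated)
Conditions: Me2CuLi (from MeLi, CuI), Et2O, −78 °C; PhS(Cl)=NtBu, THF, −78 °C → rt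
Reagents that add atoms: methyllithium, C[Li]
Why: Conjugate addition of the cuprate to the unsubstituted β-carbon C10 of the strained enone, then one-pot dehydrogenation of the enolate with the sulfinimidoyl chloride (sulfenylation at C9, syn elimination). The only β-hydrogen is on C10, so the double bond returns to C9=C10 and the net result is β-methylation.

Step 15
Reactants: 23 (4S)-4-alkyl-2-(tert-butyldimethylsilyloxy)-3-methylcyclobut-2-en-1-one
Product: 24 allylic alcohol (C6 epimers)
Conditions: PPTS, MeOH/CH2Cl2, 0 °C
Reagents that add atoms: none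
Why: Acid-catalysed methanolysis of the triethylsilyl ether. The 2-silyloxy enone should survive, because protonation of its β-carbon is disfavoured by conjugation with the carbonyl and its silyl group is the less labile one.

Step 16
Reactants: 24 allylic alcohol (C6 epimers)
Product: 25 (E)-enone (C6 ketone)
Conditions: Dess–Martin periodinane, NaHCO3, CH2Cl2, 0 °C
Reagents that add atoms: none
Why: Dess–Martin oxidation of an allylic alcohol; both C6 epimers converge on one enone.

Step 17
Reactants: 25 (E)-enone (C6 ketone)
Product: 26 cyclobutenone with tethered (5Z,7E)-2-silyloxy diene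
Conditions: tBuMe2SiOTf, Et3N, CH2Cl2, −78 → −20 °C; used at once
Reagents that add atoms: tert-butyldimethylsilyl trifluoromethanesulfonate, CC(C)(C)[Si](C)(C)OS(=O)(=O)C(F)(F)F
Why: Soft enolisation of the enone on its α′ side (C5) gives the cross-conjugated silyl dienol ether. The (Z) enol ether, with C4 trans to C7, avoids allylic strain between the quaternary C4 and the vinyl group.

Step 18
Reactants: 26 cyclobutenone with tethered (5Z,7E)-2-silyloxy diene
Product: 27 tricyclic cyclobutanone (rings A and B closed; 8α-H)
Conditions: PhMe (0.01 M), BHT (cat.), 60 °C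
Reagents that add atoms: none
Why: Concerted, asynchronous thermal [4+2] cycloaddition of normal electron demand between the 2-silyloxy diene C5=C6–C7=C8 and the strained enone C9=C10–C11=O, forming C5–C10 and C8–C9; the closest known reaction type is the intramolecular Diels–Alder reaction of cyclobutenones, whose ring strain lowers the distortion energy of the dienophile (Me2AlCl is held in reserve only, because it would favour the carbonyl-endo mode). Ring B is closed by the cycloaddition itself as a cyclohexene, and ring A is closed at the same time by the four-atom tether C1–C4 in a type 1 intramolecular mode, as a six-membered ring through the C5–C10 bond. C9 and C10 are set by the C1 stereocentre: the tether can deliver the diene only to the cyclobutenone face that carries C2, so the C10 methyl and the C9 silyloxy group end on the face of H-1. C5 is set by the exo placement of the C11 carbonyl, which alone lets the forming ring A adopt a chair with C4 and C1 gauche and gives H-5 anti to the C10 methyl (trans A/B). C8 follows from the (E) geometry of C7=C8, which puts the CH2O group cis to C4 (8α-H, the epimer of the target, corrected in step 25). The selectivity the step needs is exo over endo; it is supported by the short tether anchored on the ring carbon cis to the carbonyl, by the (Z) enol ether that holds C4 outside, and by the absence of a Lewis acid. High dilution and a radical inhibitor guard against dimerisation, and the moderate temperature against electrocyclic opening of the cyclobutenone.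

Step 19
Reactants: 27 tricyclic cyclobutanone (rings A and B closed; 8α-H)
Product: 28 6-ketone with 7α-silyloxy group
Conditions: dimethyldioxirane, acetone/CH2Cl2, −78 → −20 °C
Reagents that add atoms: dimethyldioxirane, CC1(C)OO1
Why: Rubottom oxidation. The enol ether is epoxidised from the α face (the β face is shielded by the C10 methyl and the axial C8 substituent) and a 1,4-silyl shift gives the 7α-silyloxy ketone; a dioxirane is used because a peracid would also attack the cyclobutanone in a Baeyer–Villiger reaction.

Step 20
Reactants: 28 6-ketone with 7α-silyloxy group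
Product: 29 6β,11-diol
Conditions: NaBH4, CeCl3·7H2O, MeOH/THF, −40 → 0 °C
Reagents that add atoms: none
Why: Luche-type borohydride reduction. Hydride reaches C6 from the α face, because the β face is blocked by the 1,3-diaxial methyls on C4 and C10, and gives the axial 6β-alcohol; the strained C11 ketone is reduced as well and is deliberately parked as a carbinol until step 32.

Step 21
Reactants: 29 6β,11-diol
Product: 30 11-triethylsilyl ether
Conditions: Et3SiCl, imidazole, DMAP (cat.), DMF, 0 °C
Reagents that add atoms: chlorotriethylsilane, CC[Si](Cl)(CC)CC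
Why: Selective silylation: the axial 6β-hydroxyl, flanked by two syn-axial methyl groups and the 7-silyloxy group, is far less accessible than the cyclobutanol.

Step 22
Reactants: 30 11-triethylsilyl ether
Product: 31 6β-acetate
Conditions: Ac2O, DMAP, pyridine, 50 °C
Reagents that add atoms: acetic anhydride, CC(=O)OC(C)=O
Why: DMAP-catalysed acylation of the one remaining, hindered hydroxyl. The acetate is placed now so that C6 is protected from the later oxidations.

Step 23
Reactants: 31 6β-acetate
Product: 32 3β,14-diol
Conditions: DDQ, CH2Cl2/pH 7 buffer, 0 °C → rt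
Reagents that add atoms: none
Why: Oxidative cleavage of both 4-methoxybenzyl ethers by hydride abstraction and hydrolysis; the buffer protects the silyl ethers and the acetate.

Step 24
Reactants: 32 3β,14-diol
Product: 33 3-ketone 14-aldehyde (8α-H, formyl axial)
Conditions: Dess–Martin periodinane, NaHCO3, CH2Cl2, 0 °C → rt
Reagents that add atoms: none
Why: Dess–Martin oxidation of both alcohols installs the C3 ketone of the target and the C14 aldehyde in one operation without base.

Step 25
Reactants: 33 3-ketone 14-aldehyde (8α-H, formyl axial)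
Product: 34 3-ketone 14-aldehyde (8β-H, formyl equatorial)
Conditions: DBU (0.2 equiv), CH2Cl2, −20 → 0 °C
Reagents that add atoms: none
Why: Base-catalysed epimerisation through the aldehyde enolate under thermodynamic control. The formyl group leaves the axial β position, where it is syn-axial to the C10 methyl, for the equatorial position; this is the C8 configuration of the target and the only one from which ring C can close.

Step 26
Reactants: 35 (E)-but-2-enal
Product: 37 (Z)-2-bromobut-2-enal, via dibromide 36 (not isolated)
Conditions: Br2, CH2Cl2, 0 °C; Et3N, 0 °C → rt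
Reagents that add atoms: bromine, BrBr
Why: Bromination then dehydrobromination of the α-hydrogen. The elimination gives the α-bromo enal with bromine cis to the methyl group, the more stable isomer.

Step 27
Reactants: 37 (Z)-2-bromobut-2-enal
Product: 38 (Z)-2-bromobut-2-en-1-ol
Conditions: NaBH4, CeCl3·7H2O, MeOH, 0 °C
Reagents that add atoms: none
Why: Luche 1,2-reduction of the enal, without loss of the vinylic bromide or of the alkene geometry.

Step 28
Reactants: 38 (Z)-2-bromobut-2-en-1-ol
Product: 39 [(1S,2R)-1-bromo-2-methylcyclopropyl]methanol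
Conditions: Et2Zn, CH2I2, DME, (4S,5S)-2-butyl-N,N,N′,N′-tetramethyl-1,3,2-dioxaborolane-4,5-dicarboxamide, CH2Cl2, 0 °C → rt
Reagents that add atoms: diiodomethane, ICI
Why: Asymmetric Simmons–Smith cyclopropanation of an allylic alcohol. Methylene transfer is stereospecific, so bromine stays cis to the methyl group, and the chiral dioxaborolane bound to the zinc alkoxide selects the alkene face; if the facial sense on this bromoalkene proves opposite to the model, the antipodal ligand is used.

Step 29
Reactants: 39 [(1S,2R)-1-bromo-2-methylcyclopropyl]methanol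
Product: 40 triethylsilyl ether of 39
Conditions: Et3SiCl, imidazole, CH2Cl2, 0 °C → rt
Reagents that add atoms: chlorotriethylsilane, CC[Si](Cl)(CC)CC
Why: Silylation of a primary alcohol; the same silyl group as on O-11 allows one later deprotection.

Step 30
Reactants: 34 3-ketone 14-aldehyde (8β-H); 40 triethylsilyl ether of 39
Product: 43 C14 carbinol carrying the cyclopropane (C14 epimers), via cyclopropyllithium 41 (not isolated), via cyclopropylcerium dichloride 42 (not isolated)
Conditions: 40, tBuLi (2 equiv), Et2O, −78 °C; CeCl3, THF, −78 °C; 34, −78 °C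
Reagents that add atoms: none
Why: Bromine–lithium exchange gives a tertiary cyclopropyllithium that holds its configuration, and transmetalation to cerium gives a weakly basic nucleophile. This adds to the hindered aldehyde without enolising it and should leave the C3 ketone and the acetate alone at −78 °C; the C13–C14 bond forms with retention, so C14 is cis to the C15 methyl.

Step 31
Reactants: 43 C14 carbinol carrying the cyclopropane (C14 epimers)
Product: 44 11,12,14-triol
Conditions: HF·pyridine, pyridine, THF, 0 °C
Reagents that add atoms: none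
Why: Buffered fluoride cleaves the primary and secondary triethylsilyl ethers much faster than the hindered secondary and tertiary tert-butyldimethylsilyl ethers.

Step 32
Reactants: 44 11,12,14-triol
Product: 45 11,14-diketone 12-aldehyde
Conditions: Dess–Martin periodinane (excess), NaHCO3, CH2Cl2, rt
Reagents that add atoms: none
Why: Dess–Martin oxidation of all three alcohols restores the C11 cyclobutanone and makes the C14 ketone and the C12 aldehyde. C13 is quaternary, so the 1,3-dicarbonyl unit cannot enolise.

Step 33
Reactants: 45 11,14-diketone 12-aldehyde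
Product: 46 tetracyclic α-ketol (11β-OH, 12-ketone)
Conditions: 2-mesityl-6,7-dihydro-5H-pyrrolo[2,1-c][1,2,4]triazol-2-ium chloride (20 mol%), Et3N, CH2Cl2, rt
Reagents that add atoms: none
Why: Carbene-catalysed intramolecular crossed benzoin reaction. The Breslow intermediate of the non-enolisable aldehyde adds to the strained C11 ketone in a 6-exo-trig closure of ring C; the tether through C8 reaches only one face of C11, so OH-11 ends cis to O-9, and relief of cyclobutanone strain drives the addition.

Step 34
Reactants: 46 tetracyclic α-ketol (11β-OH, 12-ketone)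
Product: 47 11β,12α-diol
Conditions: Me4NBH(OAc)3, MeCN/AcOH, −30 °C
Reagents that add atoms: none
Why: Hydroxyl-directed reduction of the Evans–Saksena type. The borohydride exchanges onto the 11β-hydroxyl and delivers hydride to the β face of C12, giving the 12α-carbinol trans to OH-11; ketones without a free neighbouring hydroxyl (C3, C14) should not be reduced at this temperature.

Step 35
Reactants: 47 11β,12α-diol
Product: 48 6β,12α-diacetate 7,9-bis-silyl ether
Conditions: Ac2O, DMAP, pyridine, rt → 40 °C
Reagents that add atoms: acetic anhydride, CC(=O)OC(C)=O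
Why: Acylation of the only secondary hydroxyl; the tertiary 11-hydroxyl does not react under these conditions.

Step 36
Reactants: 48 6β,12α-diacetate 7,9-bis-silyl ether
Product: 49 target CNP0157858.4
Conditions: HF (48% aq.), MeCN, 0 °C → rt
Reagents that add atoms: none
Why: Fluoride-mediated cleavage of both tert-butyldimethylsilyl ethers in a mildly acidic medium. This avoids acetyl migration and base-induced retro-aldol or elimination at the β-hydroxy ketone units.

## Compound list

1 | methyl 4-oxobutanoate | COC(=O)CCC=O | starting material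
2 | O-diisopinocampheylboryl derivative of 3 (isopinocampheyl groups from (−)-α-pinene, their configuration not written) | COC(=O)CC[C@H](OB(C1CC2CC(C1C)C2(C)C)C1CC2CC(C1C)C2(C)C)C(C)(C)C=C | intermediate (not isolated)
3 | methyl (4S)-4-hydroxy-5,5-dimethylhept-6-enoate | COC(=O)CC[C@H](O)C(C)(C)C=C | intermediate (not isolated)
4 | (5S)-5-(2-methylbut-3-en-2-yl)oxolan-2-one | C=CC(C)(C)[C@@H]1CCC(=O)O1 | intermediate
5 | lithium enolate of 4 | [Li]OC1=CC[C@@H](C(C)(C)C=C)O1 | intermediate (not isolated)
6 | methyl 2-[(3S,5S)-5-(2-methylbut-3-en-2-yl)-2-oxooxolan-3-yl]acetate (trans) | C=CC(C)(C)[C@@H]1C[C@@H](CC(=O)OC)C(=O)O1 | intermediate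
7 | B-alkyl-9-borabicyclo[3.3.1]nonane from 6 (boron on the terminal carbon C6) | B1(C2CCCC1CCC2)CCC(C)(C)[C@@H]1C[C@@H](CC(=O)OC)C(=O)O1 | intermediate (not isolated)
8 | methyl 2-[(3S,5S)-5-(4-hydroxy-2-methylbutan-2-yl)-2-oxooxolan-3-yl]acetate | OCCC(C)(C)[C@@H]1C[C@@H](CC(=O)OC)C(=O)O1 | intermediate
9 | methyl 2-[(3S,5S)-5-(2-methyl-4-oxobutan-2-yl)-2-oxooxolan-3-yl]acetate | O=CCC(C)(C)[C@@H]1C[C@@H](CC(=O)OC)C(=O)O1 | intermediate
10 | prop-2-yn-1-ol | C#CCO | starting material
11 | 1-methoxy-4-[(prop-2-yn-1-yloxy)methyl]benzene | C#CCOCc1ccc(OC)cc1 | intermediate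
12 | chlorobis(cyclopentadienyl)[(1E)-3-(4-methoxybenzyloxy)prop-1-enyl]zirconium | COc1ccc(COC/C=C/[Zr](Cl)(C2C=CC=C2)C2C=CC=C2)cc1 | intermediate (not isolated)
13 | 1-{[(2E)-3-iodoprop-2-en-1-yl]oxymethyl}-4-methoxybenzene | COc1ccc(COC/C=C/I)cc1 | intermediate
14 | methyl 2-[(3S,5S)-5-{(5E)-4-hydroxy-7-(4-methoxybenzyloxy)-2-methylhept-5-en-2-yl}-2-oxooxolan-3-yl]acetate (C6 epimers) | COc1ccc(COC/C=C/C(O)CC(C)(C)[C@@H]2C[C@@H](CC(=O)OC)C(=O)O2)cc1 | intermediate
15 | triethylsilyl ether of 14 (C6 epimers) | COc1ccc(COC/C=C/C(O[Si](CC)(CC)CC)CC(C)(C)[C@@H]2C[C@@H](CC(=O)OC)C(=O)O2)cc1 | intermediate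
16 | dilithium (2S)-2-[(2S,6E)-2-hydroxy-8-(4-methoxybenzyloxy)-3,3-dimethyl-5-(triethylsilyloxy)oct-6-en-1-yl]butanedioate | [Li+].[Li+].[O-]C(=O)C[C@@H](C([O-])=O)C[C@H](O)C(C)(C)CC(O[Si](CC)(CC)CC)/C=C/COCc1ccc(OC)cc1 | intermediate (not isolated)
17 | bis(4-methoxybenzyl) (2S)-2-[(2S,6E)-2,8-bis(4-methoxybenzyloxy)-3,3-dimethyl-5-(triethylsilyloxy)oct-6-en-1-yl]butanedioate | COc1ccc(COC(=O)C[C@@H](C(=O)OCc2ccc(OC)cc2)C[C@H](OCc2ccc(OC)cc2)C(C)(C)CC(O[Si](CC)(CC)CC)/C=C/COCc2ccc(OC)cc2)cc1 | intermediate
18 | dimethyl (2S)-2-[(2S,6E)-2,8-bis(4-methoxybenzyloxy)-3,3-dimethyl-5-(triethylsilyloxy)oct-6-en-1-yl]butanedioate | COC(=O)C[C@@H](C(=O)OC)C[C@H](OCc1ccc(OC)cc1)C(C)(C)CC(O[Si](CC)(CC)CC)/C=C/COCc1ccc(OC)cc1 | intermediate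
19 | (3S)-3-[(2S,6E)-2,8-bis(4-methoxybenzyloxy)-3,3-dimethyl-5-(triethylsilyloxy)oct-6-en-1-yl]-1,2-bis(trimethylsilyloxy)cyclobut-1-ene | C[Si](C)(C)OC1=C(O[Si](C)(C)C)[C@@H](C[C@H](OCc2ccc(OC)cc2)C(C)(C)CC(O[Si](CC)(CC)CC)/C=C/COCc2ccc(OC)cc2)C1 | intermediate
20 | (3S)-3-[same side chain]cyclobutane-1,2-dione | O=C1C(=O)[C@@H](C[C@H](OCc2ccc(OC)cc2)C(C)(C)CC(O[Si](CC)(CC)CC)/C=C/COCc2ccc(OC)cc2)C1 | intermediate
21 | (4S)-4-[same side chain]-2-(tert-butyldimethylsilyloxy)cyclobut-2-en-1-one | O=C1C(O[Si](C)(C)C(C)(C)C)=C[C@@H]1C[C@H](OCc2ccc(OC)cc2)C(C)(C)CC(O[Si](CC)(CC)CC)/C=C/COCc2ccc(OC)cc2 | intermediate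
22 | lithium enolate from methyl addition to 21 (methyl trans to the side chain) | [Li]OC1=C(O[Si](C)(C)C(C)(C)C)[C@@H](C)[C@@H]1C[C@H](OCc2ccc(OC)cc2)C(C)(C)CC(O[Si](CC)(CC)CC)/C=C/COCc2ccc(OC)cc2 | intermediate (not isolated)
23 | (4S)-4-[same side chain]-2-(tert-butyldimethylsilyloxy)-3-methylcyclobut-2-en-1-one | O=C1C(O[Si](C)(C)C(C)(C)C)=C(C)[C@@H]1C[C@H](OCc2ccc(OC)cc2)C(C)(C)CC(O[Si](CC)(CC)CC)/C=C/COCc2ccc(OC)cc2 | intermediate
24 | C6 alcohol of 23 (triethylsilyl group removed; C6 epimers) | O=C1C(O[Si](C)(C)C(C)(C)C)=C(C)[C@@H]1C[C@H](OCc2ccc(OC)cc2)C(C)(C)CC(O)/C=C/COCc2ccc(OC)cc2 | intermediate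
25 | (4S)-4-[(2S,6E)-2,8-bis(4-methoxybenzyloxy)-3,3-dimethyl-5-oxooct-6-en-1-yl]-2-(tert-butyldimethylsilyloxy)-3-methylcyclobut-2-en-1-one | O=C1C(O[Si](C)(C)C(C)(C)C)=C(C)[C@@H]1C[C@H](OCc2ccc(OC)cc2)C(C)(C)CC(=O)/C=C/COCc2ccc(OC)cc2 | intermediate
26 | (4S)-4-[(2S,4Z,6E)-2,8-bis(4-methoxybenzyloxy)-5-(tert-butyldimethylsilyloxy)-3,3-dimethylocta-4,6-dien-1-yl]-2-(tert-butyldimethylsilyloxy)-3-methylcyclobut-2-en-1-one (key-step precursor) | COc1ccc(COC/C=C/C(O[Si](C)(C)C(C)(C)C)=C/C(C)(C)[C@@H](OCc2ccc(OC)cc2)C[C@@H]2C(=O)C(O[Si](C)(C)C(C)(C)C)=C2C)cc1 | intermediate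
27 | tricyclic cyclobutanone (rings A, B and cyclobutane C1–C10–C9–C11): 11-ketone; 9β-silyloxy; 10β-methyl; 1β-H; 5α-H; C6=C7 silyl enol ether; 8β-CH2O(4-methoxybenzyl), 8α-H; 3β-(4-methoxybenzyloxy); silyl = tert-butyldimethylsilyl | COc1ccc(COC[C@H]2C=C(O[Si](C)(C)C(C)(C)C)[C@H]3C(C)(C)[C@@H](OCc5ccc(OC)cc5)C[C@@H]4C(=O)[C@@]2(O[Si](C)(C)C(C)(C)C)[C@]34C)cc1 | intermediate
28 | as 27 but 6-ketone and 7α-(tert-butyldimethylsilyloxy) | COc1ccc(COC[C@H]2[C@H](O[Si](C)(C)C(C)(C)C)C(=O)[C@H]3C(C)(C)[C@@H](OCc5ccc(OC)cc5)C[C@@H]4C(=O)[C@@]2(O[Si](C)(C)C(C)(C)C)[C@]34C)cc1 | intermediate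
29 | 6β,11-diol from 28 (6β-OH axial; C11 carbinol of either configuration) | COc1ccc(COC[C@H]2[C@H](O[Si](C)(C)C(C)(C)C)[C@@H](O)[C@H]3C(C)(C)[C@@H](OCc5ccc(OC)cc5)C[C@@H]4C(O)[C@@]2(O[Si](C)(C)C(C)(C)C)[C@]34C)cc1 | intermediate
30 | 11-triethylsilyl ether of 29 (6β-OH free) | COc1ccc(COC[C@H]2[C@H](O[Si](C)(C)C(C)(C)C)[C@@H](O)[C@H]3C(C)(C)[C@@H](OCc5ccc(OC)cc5)C[C@@H]4C(O[Si](CC)(CC)CC)[C@@]2(O[Si](C)(C)C(C)(C)C)[C@]34C)cc1 | intermediate
31 | 6β-acetate of 30 | COc1ccc(COC[C@H]2[C@H](O[Si](C)(C)C(C)(C)C)[C@@H](OC(C)=O)[C@H]3C(C)(C)[C@@H](OCc5ccc(OC)cc5)C[C@@H]4C(O[Si](CC)(CC)CC)[C@@]2(O[Si](C)(C)C(C)(C)C)[C@]34C)cc1 | intermediate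
32 | 3β,14-diol (both 4-methoxybenzyl groups removed from 31) | OC[C@H]2[C@H](O[Si](C)(C)C(C)(C)C)[C@@H](OC(C)=O)[C@H]3C(C)(C)[C@@H](O)C[C@@H]4C(O[Si](CC)(CC)CC)[C@@]2(O[Si](C)(C)C(C)(C)C)[C@]34C | intermediate
33 | 3-ketone 14-aldehyde with 8α-H (formyl β, axial) | O=C[C@H]2[C@H](O[Si](C)(C)C(C)(C)C)[C@@H](OC(C)=O)[C@H]3C(C)(C)C(=O)C[C@@H]4C(O[Si](CC)(CC)CC)[C@@]2(O[Si](C)(C)C(C)(C)C)[C@]34C | intermediate
34 | 3-ketone 14-aldehyde with 8β-H (formyl α, equatorial) | O=C[C@@H]2[C@H](O[Si](C)(C)C(C)(C)C)[C@@H](OC(C)=O)[C@H]3C(C)(C)C(=O)C[C@@H]4C(O[Si](CC)(CC)CC)[C@@]2(O[Si](C)(C)C(C)(C)C)[C@]34C | intermediate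
35 | (E)-but-2-enal (crotonaldehyde) | C/C=C/C=O | starting material
36 | 2,3-dibromobutanal (racemic) | CC(Br)C(Br)C=O | intermediate (not isolated)
37 | (Z)-2-bromobut-2-enal | C/C=C(\Br)C=O | intermediate
38 | (Z)-2-bromobut-2-en-1-ol | C/C=C(\Br)CO | intermediate
39 | [(1S,2R)-1-bromo-2-methylcyclopropyl]methanol (bromine cis to methyl) | Br[C@]1(C[C@H]1C)CO | intermediate
40 | {[(1S,2R)-1-bromo-2-methylcyclopropyl]methoxy}triethylsilane | Br[C@]1(C[C@H]1C)CO[Si](CC)(CC)CC | intermediate
41 | cyclopropyllithium from 40 (lithium in place of bromine, retention) | [Li][C@]1(C[C@H]1C)CO[Si](CC)(CC)CC | intermediate (not isolated)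
42 | cyclopropylcerium dichloride from 41 | Cl[Ce](Cl)[C@]1(C[C@H]1C)CO[Si](CC)(CC)CC | intermediate (not isolated)
43 | adduct of 42 and 34: C14 carbinol (epimers) bearing the 1-(triethylsilyloxymethyl)-2-methylcyclopropyl group; C14 cis to the cyclopropane methyl | CC[Si](CC)(CC)OC[C@@]1(C[C@H]1C)C(O)[C@@H]2[C@H](O[Si](C)(C)C(C)(C)C)[C@@H](OC(C)=O)[C@H]3C(C)(C)C(=O)C[C@@H]4C(O[Si](CC)(CC)CC)[C@@]2(O[Si](C)(C)C(C)(C)C)[C@]34C | intermediate
44 | 11,12,14-triol (both triethylsilyl groups removed from 43) | OC[C@@]1(C[C@H]1C)C(O)[C@@H]2[C@H](O[Si](C)(C)C(C)(C)C)[C@@H](OC(C)=O)[C@H]3C(C)(C)C(=O)C[C@@H]4C(O)[C@@]2(O[Si](C)(C)C(C)(C)C)[C@]34C | intermediate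
45 | 3,11,14-triketone 12-aldehyde (ring C open between C11 and C12) | O=C[C@@]1(C[C@H]1C)C(=O)[C@@H]2[C@H](O[Si](C)(C)C(C)(C)C)[C@@H](OC(C)=O)[C@H]3C(C)(C)C(=O)C[C@@H]4C(=O)[C@@]2(O[Si](C)(C)C(C)(C)C)[C@]34C | intermediate
46 | tetracyclic α-ketol: 11β-OH, 12-ketone, 14-ketone, 3-ketone, 6β-OAc, 7α- and 9β-(tert-butyldimethylsilyloxy) | CC(=O)O[C@@H]1[C@@H](O[Si](C)(C)C(C)(C)C)[C@H]2C(=O)[C@]3(C[C@H]3C)C(=O)[C@@]3(O)[C@H]4CC(=O)C(C)(C)[C@H]1[C@@]4(C)[C@@]23O[Si](C)(C)C(C)(C)C | intermediate
47 | 11β,12α-diol from 46 | CC(=O)O[C@@H]1[C@@H](O[Si](C)(C)C(C)(C)C)[C@H]2C(=O)[C@]3(C[C@H]3C)[C@@H](O)[C@@]3(O)[C@H]4CC(=O)C(C)(C)[C@H]1[C@@]4(C)[C@@]23O[Si](C)(C)C(C)(C)C | intermediate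
48 | 6β,12α-diacetate 7α,9β-bis(tert-butyldimethylsilyl) ether | CC(=O)O[C@@H]1[C@@H](O[Si](C)(C)C(C)(C)C)[C@H]2C(=O)[C@]3(C[C@H]3C)[C@@H](OC(C)=O)[C@@]3(O)[C@H]4CC(=O)C(C)(C)[C@H]1[C@@]4(C)[C@@]23O[Si](C)(C)C(C)(C)C | intermediate
49 | CNP0157858.4 | CC(=O)O[C@@H]1[C@@H](O)[C@H]2C(=O)[C@]3(C[C@H]3C)[C@@H](OC(C)=O)[C@@]3(O)[C@H]4CC(=O)C(C)(C)[C@H]1[C@@]4(C)[C@@]23O | target

## Step count and least certain steps

Total: 36 steps. Longest linear sequence: 30 steps (steps 1–4, 7–25 and 30–36). The side branches are steps 5–6 (to 13) and steps 26–29 (to 40).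

**Step 18 (key step).** Three things may go wrong. Discrimination between the carbonyl-exo and carbonyl-endo transition states may be poor, which would give a cis A/B fusion. The tetrasubstituted, donor-substituted double bond may react slowly. And the cyclobutenone may open thermally to a vinylketene before it cyclises. Fallback: starting from 26, the same two bonds are made stepwise. TiCl4 in CH2Cl2 at −78 °C should trigger a Mukaiyama–Michael addition of the silyl enol ether carbon C5 to C10, followed by an intramolecular Michael addition of the resulting C9 enolate to C8. After aqueous work-up this gives the tricyclic 6,11-diketone F1, in which C5 is α to a ketone and can settle to the trans ring fusion. Kinetic enolisation of F1 toward the C7 methylene with LiN(SiMe3)2 and tBuMe2SiCl returns to 27.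

**Step 14.** The cuprate may desilylate or add 1,2 to the strained carbonyl, and sulfenylation of the fully substituted, oxygen-bearing enolate carbon may be too slow for the one-pot dehydrogenation. Fallback: starting from 21, Me2CuLi is added in the presence of Me3SiCl, giving the mixed enediol bis-silyl ether F2. Saegusa–Ito oxidation with Pd(OAc)2 (divalent palladium attacks C9 with loss of the more labile trimethylsilyl group, then β-hydride elimination from C10) returns to 23.

**Step 11.** Electron transfer from sodium may cleave the allylic or benzylic ethers, or enolise the ester next to C1 and erode its configuration. Fallback: starting from 18, reduction with iBu2AlH at −78 °C gives the dialdehyde F3. A pinacol cyclisation with SmI2 gives the cyclobutane-1,2-diol F4, and double Swern oxidation returns to 20.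

**Step 25.** The C8 enolate may expel the axial 7-silyloxy group (β-elimination) faster than it is reprotonated. Fallback: starting from 33, the axial aldehyde is carried on unchanged. Addition of 42 gives the 8α-H carbinol F5, HF·pyridine gives the triol F6, and Dess–Martin oxidation gives the keto aldehyde F7. In F7, C8 is α to the C14 ketone and is equilibrated by the amine base of the benzoin step. Only the isomer with C14 equatorial can close ring C, so the sequence returns at 46.

**Step 34.** After C12 is reduced, the new 12-hydroxyl may direct a second hydride to the C14 ketone (over-reduction). Fallback: starting from 46, the reduction is run with excess reagent at room temperature so that both C12 and C14 are reduced, giving the 11,12,14-triol F8. Oxidation with TEMPO and PhI(OAc)2 should then take the less hindered C14 carbinol (one quaternary neighbour instead of two) back to the ketone, returning to 47.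

## Further compounds

F1 | step 18 | tricyclic 6,11-diketone (27 with C6 ketone and C7 methylene) | COc1ccc(COC[C@H]2CC(=O)[C@H]3C(C)(C)[C@@H](OCc5ccc(OC)cc5)C[C@@H]4C(=O)[C@@]2(O[Si](C)(C)C(C)(C)C)[C@]34C)cc1
F2 | step 14 | mixed enediol bis-silyl ether: 1-(trimethylsilyloxy)-2-(tert-butyldimethylsilyloxy)-3-methyl-4-alkylcyclobut-1-ene | C[Si](C)(C)OC1=C(O[Si](C)(C)C(C)(C)C)[C@@H](C)[C@@H]1C[C@H](OCc2ccc(OC)cc2)C(C)(C)CC(O[Si](CC)(CC)CC)/C=C/COCc2ccc(OC)cc2
F3 | step 11 | (2S)-2-[(2S,6E)-2,8-bis(4-methoxybenzyloxy)-3,3-dimethyl-5-(triethylsilyloxy)oct-6-en-1-yl]butanedial | O=CC[C@@H](C=O)C[C@H](OCc1ccc(OC)cc1)C(C)(C)CC(O[Si](CC)(CC)CC)/C=C/COCc1ccc(OC)cc1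
F4 | step 11 | (3R)-3-[same side chain]cyclobutane-1,2-diol (carbinol configurations not controlled) | OC1C(O)[C@@H](C[C@H](OCc2ccc(OC)cc2)C(C)(C)CC(O[Si](CC)(CC)CC)/C=C/COCc2ccc(OC)cc2)C1
F5 | step 25 | 8α-H epimer of 43 | CC[Si](CC)(CC)OC[C@@]1(C[C@H]1C)C(O)[C@H]2[C@H](O[Si](C)(C)C(C)(C)C)[C@@H](OC(C)=O)[C@H]3C(C)(C)C(=O)C[C@@H]4C(O[Si](CC)(CC)CC)[C@@]2(O[Si](C)(C)C(C)(C)C)[C@]34C
F6 | step 25 | 8α-H epimer of 44 | OC[C@@]1(C[C@H]1C)C(O)[C@H]2[C@H](O[Si](C)(C)C(C)(C)C)[C@@H](OC(C)=O)[C@H]3C(C)(C)C(=O)C[C@@H]4C(O)[C@@]2(O[Si](C)(C)C(C)(C)C)[C@]34C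
F7 | step 25 | 8α-H epimer of 45 | O=C[C@@]1(C[C@H]1C)C(=O)[C@H]2[C@H](O[Si](C)(C)C(C)(C)C)[C@@H](OC(C)=O)[C@H]3C(C)(C)C(=O)C[C@@H]4C(=O)[C@@]2(O[Si](C)(C)C(C)(C)C)[C@]34C
F8 | step 34 | 11β,12α,14-triol (C14 carbinol configuration not controlled) | CC(=O)O[C@@H]1[C@@H](O[Si](C)(C)C(C)(C)C)[C@H]2C(O)[C@]3(C[C@H]3C)[C@@H](O)[C@@]3(O)[C@H]4CC(=O)C(C)(C)[C@H]1[C@@]4(C)[C@@]23O[Si](C)(C)C(C)(C)C
A1 | alternative 1 | pentacyclic isoxazoline (C8–C14 and O–C7 formed; 9,11-acetonide) | CC(=O)O[C@@H]1[C@@H](ON=5)[C@H]2C5[C@]3(C[C@H]3C)[C@@H](OC(C)=O)[C@@]3(OC6(C)C)[C@H]4CC(=O)C(C)(C)[C@H]1[C@@]4(C)[C@@]23O6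
A2 | alternative 1 | aldoxime with C7=C8 alkene in ring B (9,11-acetonide; oxime carbon C14 on C13) | CC(=O)O[C@@H]1C=C[C@@]23OC(C)(C)O[C@]2([C@H](OC(C)=O)[C@@]5(C[C@H]5C)/C=N/O)[C@H]4CC(=O)C(C)(C)[C@H]1[C@@]34C
A3 | alternative 2 | 4,5-dimethoxy-1-methylspiro[2.5]octa-4,7-dien-6-one (single enantiomer) | O=C1C=C[C@]2(C[C@H]2C)C(OC)=C1OC
A4 | alternative 2 | 4-[2-(methanesulfonyloxy)propyl]-2,3-dimethoxyphenol (single enantiomer, inverted at the carbinol carbon relative to A3) | COc1c(O)ccc(C[C@@H](OS(C)(=O)=O)C)c1OC
A5 | alternative 3 | tricyclic cyclobutanecarboxylate (rings A and B plus cyclobutane) | C=C[C@@H]1[C@H](O[Si](C)(C)C(C)(C)C)C[C@H]2C(C)(C)C3(OCCO3)C[C@@H]4[C@H](C(=O)OC)[C@@]1(O[Si](CC)(CC)CC)[C@]24C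
A6 | alternative 3 | α-diazo hydrindanone (diazo on C11, ketone C12) | C=C[C@@H]1[C@H](O[Si](C)(C)C(C)(C)C)C[C@H]2C(C)(C)C3(OCCO3)C[C@@H]4C(=[N+]=[N-])C(=O)[C@@]1(O[Si](CC)(CC)CC)[C@]24C
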